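**Retrosynthetic overview**
1. Target ⇒ tricyclic alcohol 15 + protected (9Z)-hydroxy acid 20 (ester bond at C10–O; 20 from alkyne alkylation and semihydrogenation). The last operation is acidolysis of all protecting groups and epimerisation of C2.
2. 15 ⇒ cedr-8-ene diester 11 by allylic oxidation at C10, 1,2-reduction and reduction of the C13 ester.
3. 11 ⇒ spirocyclohexadiene 9 by base isomerisation and intramolecular Michael closure of the C6–C7 bond (third ring, the bicyclo[3.2.1]octene).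
4. 9 ⇒ para-alkyl benzoate 8 by a samarium-mediated reductive ipso-spirocyclisation that destroys the arene and forms the cyclopentane (C1–C5 bond). The two equivalent arms of the ring are told apart only in the Michael step.
5. 8 ⇒ aryl(mesityl)iodonium salt 3 (from mesitylene and tert-butyl 4-iodobenzoate) + aldehyde 6 by organocatalytic α-arylation. Ring order: arene six-membered ring, then spiro cyclopentane, then bridged five-membered ring.

Assumption: positions are given in cedrane numbering (C1 spiro carbon, C2 formyl-bearing CH, C5 ring-fusion CH, C6 quaternary carbon with C13 = CH2OH and C14 = CH3, C7 bridgehead, C8=C9 with C15 carboxyl on C8, C10 carbinol, C11 methylene bridge, C12 formyl carbon). The benzylic centre is installed as R on purpose: it steers the spirocyclisation and is inverted to the target's 2S at the end.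

**Step 1**
Reactants: 1 tert-butyl 4-iodobenzoate; 2 mesitylene
Product: 3 [4-(tert-butoxycarbonyl)phenyl](2,4,6-trimethylphenyl)iodonium trifluoromethanesulfonate
Conditions: mCPBA, TsOH·H2O (1.0 equiv), CH2Cl2/CF3CH2OH 1:1, rt; then aq NaOTf wash, precipitation from Et2O
Reagents that add atoms: sodium trifluoromethanesulfonate, [Na+].[O-]S(=O)(=O)C(F)(F)F
Why: One-pot oxidation of the aryl iodide to a trivalent-iodine tosylate and electrophilic aromatic substitution on mesitylene (Olofsson-type diaryliodonium synthesis) consumes the sulfonic acid as counter-ion, so the tert-butyl ester should survive, and anion metathesis gives the triflate; no stereocentre is formed.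

**Step 2**
Reactants: 4 glutaraldehyde (50% aq, 3 equiv); 5 methyl 2-(triphenyl-λ5-phosphanylidene)propanoate
Product: 6 methyl (2E)-2-methyl-7-oxohept-2-enoate
Conditions: CH2Cl2, slow addition of 5, 0 °C to rt
Reagents that add atoms: none
Why: Wittig olefination with a stabilised ylide is E-selective for the trisubstituted enoate, and excess dialdehyde holds it at mono-olefination; no stereocentre is formed.

**Step 3**
Reactants: 3; 6 (2 equiv)
Product: 8 methyl (2E,6R)-6-[4-(tert-butoxycarbonyl)phenyl]-7,7-dimethoxy-2-methylhept-2-enoate, via aryl aldehyde 7 (not isolated)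
Conditions: CuBr (10 mol%), 5-benzyl-2-tert-butyl-3-methylimidazolidin-4-one·CCl3CO2H (10 mol%, the enantiomer that gives 6R), NaHCO3, toluene/Et2O 2:1, 23 °C; filter; then HC(OMe)3, MeOH, PPTS (5 mol%), 0 °C
Reagents that add atoms: trimethyl orthoformate, COC(OC)OC
Why: The chiral enamine of 6 is arylated by the aryl–copper species formed from 3 and CuBr (MacMillan organocatalytic α-arylation, mesityl being the non-transferred group), the imidazolidinone shielding one enamine face so the benzylic centre (cedrane C2) forms as R, and immediate acetalisation protects the racemisation-prone α-aryl aldehyde.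

**Step 4**
Reactants: 8
Product: 9 tert-butyl (1R,4S)-1-(dimethoxymethyl)-4-(1-methoxy-1-oxopropan-2-yl)spiro[4.5]deca-6,9-diene-8-carboxylate (mixture at C8 and at the propanoate α-carbon, both erased in step 5)
Conditions: SmI2 (2.5 equiv), HMPA (10 equiv), t-BuOH (2.2 equiv), THF (0.01 M), slow addition of 8, −20 to 0 °C
Reagents that add atoms: none
Why: Proposed new method: SmI2–HMPA transfers one electron to the α-methyl enoate, the β-carbon radical (C5) of the samarium enolate adds 5-exo to the ring carbon para to the ester (ipso attack, the cyclohexadienyl radical being captodatively stabilised by CO2tBu), a second SmI2 reduces it to the ester trienolate and t-BuOH protonates both enolates, the closest known reaction being the SmI2–HMPA ketyl–arene ipso-spirocyclisation onto para-alkoxycarbonyl arenes; C5 is set trans to the benzylic dimethoxymethyl group through a chair-like transition state with both substituents pseudo-equatorial.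

**Step 5**
Reactants: 9
Product: 11 8-tert-butyl 6-methyl (1R,2R,5R,6S,7S)-2-(dimethoxymethyl)-6-methyltricyclo[5.3.1.0(1,5)]undec-8-ene-6,8-dicarboxylate, via conjugated dienoate 10 (not isolated)
Conditions: KOtBu (0.3 equiv), t-BuOH/THF 1:4, 0 °C to rt; AcOH quench
Reagents that add atoms: none
Why: Base moves the skipped diene into conjugation through the ester trienolate, and the C6 ester enolate then closes 5-exo onto C7 of the ring arm on its own face of the cyclopentane (intramolecular Michael addition, which fixes C1 and C7); a potassium-bridged synclinal transition state should place CO2Me endo and CH3 exo at C6, and γ-protonation gives the conjugated 8-ene ester.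

**Step 6**
Reactants: 11
Product: 12 8-tert-butyl 6-methyl (1S,2R,5R,6S,7S)-2-(dimethoxymethyl)-6-methyl-10-oxotricyclo[5.3.1.0(1,5)]undec-8-ene-6,8-dicarboxylate
Conditions: Rh2(C6H10NO)4 (dirhodium tetrakis(caprolactamate), 1 mol%), t-BuOOH (70% aq, 5 equiv), K2CO3, CH2Cl2, rt
Reagents that add atoms: tert-butyl hydroperoxide, CC(C)(C)OO
Why: Radical allylic C–H oxidation by the tert-butylperoxyl radical (Doyle-type oxidation) can only strike C10, the other allylic position C7 being a bridgehead, and gives the γ-oxo enoate without touching a stereocentre.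

**Step 7**
Reactants: 12
Product: 14 tert-butyl (1S,2R,5S,6S,7R,10S)-2-(dimethoxymethyl)-10-hydroxy-6-(hydroxymethyl)-6-methyltricyclo[5.3.1.0(1,5)]undec-8-ene-8-carboxylate, via hydroxy ester 13 (not isolated)
Conditions: NaBH4, CeCl3·7H2O, MeOH, −78 to −40 °C; evaporate; then LiBH4 (5 equiv), THF/MeOH 20:1, 0 to 40 °C
Reagents that add atoms: none
Why: Luche 1,2-reduction is expected to deliver hydride to the C10 ketone from the exo face (side of the C11 bridge, axial attack; the endo face is screened by the C5–C6 bridge), setting 10S, and LiBH4 then reduces the methyl ester (ester reduction) while the tert-butyl enoate is inert.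

**Step 8**
Reactants: 14
Product: 15 tert-butyl (1S,2R,5S,6S,7R,10S)-6-({[tert-butyl(dimethyl)silyl]oxy}methyl)-2-(dimethoxymethyl)-10-hydroxy-6-methyltricyclo[5.3.1.0(1,5)]undec-8-ene-8-carboxylate
Conditions: TBSCl (1.1 equiv), imidazole, CH2Cl2, 0 °C
Reagents that add atoms: tert-butyldimethylsilyl chloride, CC(C)(C)[Si](C)(C)Cl
Why: Silyl ether formation is selective for the primary hydroxyl over the secondary allylic hydroxyl flanked by the quaternary C1; no stereocentre changes.

**Step 9**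
Reactants: 16 oct-7-yn-1-ol
Product: 17 tert-butyldimethyl(oct-7-yn-1-yloxy)silane
Conditions: TBSCl, imidazole, DMF, rt
Reagents that add atoms: tert-butyldimethylsilyl chloride, CC(C)(C)[Si](C)(C)Cl
Why: Standard silyl ether protection of the primary alcohol; no stereocentre.

**Step 10**
Reactants: 17; 18 8-bromooctanoic acid
Product: 19 16-{[tert-butyl(dimethyl)silyl]oxy}hexadec-9-ynoic acid
Conditions: n-BuLi (1.0 equiv) on 17 and n-BuLi (1.0 equiv) on 18 separately, THF, −78 °C; combine, HMPA, −78 °C to rt; citric acid work-up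
Reagents that add atoms: none
Why: SN2 alkylation of the lithium acetylide by the primary bromide of lithium 8-bromooctanoate builds the C16 chain in one step; no stereocentre.

**Step 11**
Reactants: 19
Product: 20 (9Z)-16-{[tert-butyl(dimethyl)silyl]oxy}hexadec-9-enoic acid
Conditions: H2 (1 atm), Pd/CaCO3 poisoned with Pb(OAc)2, quinoline, EtOAc, rt
Reagents that add atoms: none
Why: Lindlar semihydrogenation adds H2 syn to the alkyne and stops at the alkene, fixing the 9Z geometry.

**Step 12**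
Reactants: 15; 20
Product: 21 tert-butyl (1S,2R,5S,6S,7R,10S)-6-({[tert-butyl(dimethyl)silyl]oxy}methyl)-10-{[(9Z)-16-{[tert-butyl(dimethyl)silyl]oxy}hexadec-9-enoyl]oxy}-2-(dimethoxymethyl)-6-methyltricyclo[5.3.1.0(1,5)]undec-8-ene-8-carboxylate
Conditions: 20, 2,4,6-trichlorobenzoyl chloride, Et3N, THF, rt; then 15, DMAP (2 equiv), toluene, rt to 60 °C
Reagents that add atoms: none
Why: Yamaguchi esterification (mixed anhydride, DMAP acyl transfer) acylates the hindered secondary alcohol at oxygen, so C10 keeps its 10S configuration.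

**Step 13**
Reactants: 21
Product: 23 (1S,2S,5S,6S,7R,10S)-2-formyl-10-{[(9Z)-16-hydroxyhexadec-9-enoyl]oxy}-6-(hydroxymethyl)-6-methyltricyclo[5.3.1.0(1,5)]undec-8-ene-8-carboxylic acid (CNP0148862.2), via 2R aldehyde 22 (not isolated)
Conditions: TFA/CH2Cl2/H2O 10:10:1, 0 °C to rt; evaporate; then DBU (2.5 equiv), CH2Cl2, rt; aq citric acid
Reagents that add atoms: water, O
Why: Aqueous TFA cleaves the tert-butyl ester (acidolysis), the dimethyl acetal and both silyl ethers, and DBU enolisation of the α-formyl CH then epimerises C2 to the 2S aldehyde, expected to be the thermodynamic epimer because its formyl group lies over the small C11 methylene instead of 1,3-syn to the C10 acyloxy group.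

**Compound list**
1 | tert-butyl 4-iodobenzoate | CC(C)(C)OC(=O)c1ccc(I)cc1 | starting material
2 | mesitylene (1,3,5-trimethylbenzene) | Cc1cc(C)cc(C)c1 | starting material
3 | [4-(tert-butoxycarbonyl)phenyl](2,4,6-trimethylphenyl)iodonium trifluoromethanesulfonate | CC(C)(C)OC(=O)c1ccc(cc1)[I+]c1c(C)cc(C)cc1C.[O-]S(=O)(=O)C(F)(F)F | intermediate
4 | glutaraldehyde (pentanedial) | O=CCCCC=O | starting material
5 | methyl 2-(triphenyl-λ5-phosphanylidene)propanoate | COC(=O)C(C)=P(c1ccccc1)(c1ccccc1)c1ccccc1 | starting material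
6 | methyl (2E)-2-methyl-7-oxohept-2-enoate | COC(=O)/C(C)=C/CCCC=O | intermediate
7 | methyl (2E,6R)-6-[4-(tert-butoxycarbonyl)phenyl]-2-methyl-7-oxohept-2-enoate | COC(=O)/C(C)=C/CC[C@@H](C=O)c1ccc(C(=O)OC(C)(C)C)cc1 | intermediate
8 | methyl (2E,6R)-6-[4-(tert-butoxycarbonyl)phenyl]-7,7-dimethoxy-2-methylhept-2-enoate | COC(=O)/C(C)=C/CC[C@@H](C(OC)OC)c1ccc(C(=O)OC(C)(C)C)cc1 | intermediate
9 | tert-butyl (1R,4S)-1-(dimethoxymethyl)-4-(1-methoxy-1-oxopropan-2-yl)spiro[4.5]deca-6,9-diene-8-carboxylate (mixture at C8 and the propanoate α-carbon) | COC(=O)C(C)[C@@H]1CC[C@@H](C(OC)OC)C12C=CC(C(=O)OC(C)(C)C)C=C2 | intermediate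
10 | tert-butyl (1R,4S,5S)-1-(dimethoxymethyl)-4-(1-methoxy-1-oxopropan-2-yl)spiro[4.5]deca-6,8-diene-8-carboxylate | COC(=O)C(C)[C@@H]1CC[C@@H](C(OC)OC)[C@]12CC=C(C(=O)OC(C)(C)C)C=C2 | intermediate
11 | 8-tert-butyl 6-methyl (1R,2R,5R,6S,7S)-2-(dimethoxymethyl)-6-methyltricyclo[5.3.1.0(1,5)]undec-8-ene-6,8-dicarboxylate | C[C@@]1(C(=O)OC)[C@H]2C[C@@]3(CC=C2C(=O)OC(C)(C)C)[C@H](C(OC)OC)CC[C@@H]13 | intermediate
12 | 8-tert-butyl 6-methyl (1S,2R,5R,6S,7S)-2-(dimethoxymethyl)-6-methyl-10-oxotricyclo[5.3.1.0(1,5)]undec-8-ene-6,8-dicarboxylate | C[C@@]1(C(=O)OC)[C@H]2C[C@@]3(C(=O)C=C2C(=O)OC(C)(C)C)[C@H](C(OC)OC)CC[C@@H]13 | intermediate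
13 | 8-tert-butyl 6-methyl (1S,2R,5R,6S,7S,10S)-2-(dimethoxymethyl)-10-hydroxy-6-methyltricyclo[5.3.1.0(1,5)]undec-8-ene-6,8-dicarboxylate | C[C@@]1(C(=O)OC)[C@H]2C[C@@]3([C@@H](O)C=C2C(=O)OC(C)(C)C)[C@H](C(OC)OC)CC[C@@H]13 | intermediate
14 | tert-butyl (1S,2R,5S,6S,7R,10S)-2-(dimethoxymethyl)-10-hydroxy-6-(hydroxymethyl)-6-methyltricyclo[5.3.1.0(1,5)]undec-8-ene-8-carboxylate | C[C@@]1(CO)[C@H]2C[C@@]3([C@@H](O)C=C2C(=O)OC(C)(C)C)[C@H](C(OC)OC)CC[C@@H]13 | intermediate
15 | tert-butyl (1S,2R,5S,6S,7R,10S)-6-({[tert-butyl(dimethyl)silyl]oxy}methyl)-2-(dimethoxymethyl)-10-hydroxy-6-methyltricyclo[5.3.1.0(1,5)]undec-8-ene-8-carboxylate | C[C@@]1(CO[Si](C)(C)C(C)(C)C)[C@H]2C[C@@]3([C@@H](O)C=C2C(=O)OC(C)(C)C)[C@H](C(OC)OC)CC[C@@H]13 | intermediate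
16 | oct-7-yn-1-ol | OCCCCCCC#C | starting material
17 | tert-butyldimethyl(oct-7-yn-1-yloxy)silane | C#CCCCCCCO[Si](C)(C)C(C)(C)C | intermediate
18 | 8-bromooctanoic acid | OC(=O)CCCCCCCBr | starting material
19 | 16-{[tert-butyl(dimethyl)silyl]oxy}hexadec-9-ynoic acid | OC(=O)CCCCCCCC#CCCCCCCO[Si](C)(C)C(C)(C)C | intermediate
20 | (9Z)-16-{[tert-butyl(dimethyl)silyl]oxy}hexadec-9-enoic acid | OC(=O)CCCCCCC/C=C\CCCCCCO[Si](C)(C)C(C)(C)C | intermediate
21 | tert-butyl (1S,2R,5S,6S,7R,10S)-6-({[tert-butyl(dimethyl)silyl]oxy}methyl)-10-{[(9Z)-16-{[tert-butyl(dimethyl)silyl]oxy}hexadec-9-enoyl]oxy}-2-(dimethoxymethyl)-6-methyltricyclo[5.3.1.0(1,5)]undec-8-ene-8-carboxylate | C[C@@]1(CO[Si](C)(C)C(C)(C)C)[C@H]2C[C@@]3([C@@H](OC(=O)CCCCCCC/C=C\CCCCCCO[Si](C)(C)C(C)(C)C)C=C2C(=O)OC(C)(C)C)[C@H](C(OC)OC)CC[C@@H]13 | intermediate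
22 | (1S,2R,5S,6S,7R,10S)-2-formyl-10-{[(9Z)-16-hydroxyhexadec-9-enoyl]oxy}-6-(hydroxymethyl)-6-methyltricyclo[5.3.1.0(1,5)]undec-8-ene-8-carboxylic acid (C2 epimer of the target) | C[C@@]1(CO)[C@H]2C[C@@]3([C@@H](OC(=O)CCCCCCC/C=C\CCCCCCO)C=C2C(=O)O)[C@H](C=O)CC[C@@H]13 | intermediate
23 | (1S,2S,5S,6S,7R,10S)-2-formyl-10-{[(9Z)-16-hydroxyhexadec-9-enoyl]oxy}-6-(hydroxymethyl)-6-methyltricyclo[5.3.1.0(1,5)]undec-8-ene-8-carboxylic acid | C[C@@]1(CO)[C@H]2C[C@@]3([C@@H](OC(=O)CCCCCCC/C=C\CCCCCCO)C=C2C(=O)O)[C@@H](C=O)CC[C@@H]13 | target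

**Totals**
Total step count: 13. Longest linear sequence: 9 steps (1, 3, 4, 5, 6, 7, 8, 12, 13).

**Three steps most likely to fail**

Step 4. The reductive ipso-cyclisation is unprecedented for an enoate; plain conjugate reduction, ortho attack or poor trans selectivity are the likely failures. The fallback sets out from 8 and comes back at 9, and replaces electron transfer by a neutral radical chain. Conjugate addition of benzeneselenol (PhSeSePh, NaBH4, EtOH, AcOH) to the enoate gives methyl (6R)-6-[4-(tert-butoxycarbonyl)phenyl]-7,7-dimethoxy-2-methyl-3-(phenylselanyl)heptanoate F1. Slow addition of Bu3SnH with AIBN in refluxing benzene then generates the same C5 radical from the C–Se bond; it cyclises onto the ipso carbon and the cyclohexadienyl radical is quenched by the stannane to give 9 (any conjugated diene isomers also feed step 5).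

Step 5. The C6–H is less acidic than the ring γ-hydrogens, so the Michael closure may stall or give the wrong C6 epimer. The fallback sets out from 9 and comes back at 15, and uses an aldehyde donor instead of an ester enolate. LiBH4 reduces the methyl ester of 9 (the unconjugated tert-butyl ester survives) to tert-butyl (1R,4S)-1-(dimethoxymethyl)-4-(1-hydroxypropan-2-yl)spiro[4.5]deca-6,9-diene-8-carboxylate F2. Dess–Martin periodinane gives tert-butyl (1R,4S)-1-(dimethoxymethyl)-4-(1-oxopropan-2-yl)spiro[4.5]deca-6,9-diene-8-carboxylate F3. DBU (or catalytic pyrrolidine) then conjugates the diene and closes the ring through the much more acidic aldehyde, giving tert-butyl (1R,2R,5R,6S,7R)-2-(dimethoxymethyl)-6-formyl-6-methyltricyclo[5.3.1.0(1,5)]undec-8-ene-8-carboxylate F4. NaBH4 gives tert-butyl (1R,2R,5R,6S,7R)-2-(dimethoxymethyl)-6-(hydroxymethyl)-6-methyltricyclo[5.3.1.0(1,5)]undec-8-ene-8-carboxylate F5, and TBSCl/imidazole gives tert-butyl (1R,2R,5R,6S,7R)-6-({[tert-butyl(dimethyl)silyl]oxy}methyl)-2-(dimethoxymethyl)-6-methyltricyclo[5.3.1.0(1,5)]undec-8-ene-8-carboxylate F6. Allylic oxidation as in step 6 gives tert-butyl (1S,2R,5S,6S,7R)-6-({[tert-butyl(dimethyl)silyl]oxy}methyl)-2-(dimethoxymethyl)-6-methyl-10-oxotricyclo[5.3.1.0(1,5)]undec-8-ene-8-carboxylate F7, and Luche reduction of F7 gives 15.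

Step 7. The face of hydride attack at C10 is predicted, not proven; both faces carry one close hydrogen. The fallback sets out from 12 and comes back at 21, and installs the ester with inversion instead of retention. If hydride enters from the endo face, the Luche product is 8-tert-butyl 6-methyl (1S,2R,5R,6S,7S,10R)-2-(dimethoxymethyl)-10-hydroxy-6-methyltricyclo[5.3.1.0(1,5)]undec-8-ene-6,8-dicarboxylate F8. LiBH4 gives tert-butyl (1S,2R,5S,6S,7R,10R)-2-(dimethoxymethyl)-10-hydroxy-6-(hydroxymethyl)-6-methyltricyclo[5.3.1.0(1,5)]undec-8-ene-8-carboxylate F9, and TBSCl/imidazole gives tert-butyl (1S,2R,5S,6S,7R,10R)-6-({[tert-butyl(dimethyl)silyl]oxy}methyl)-2-(dimethoxymethyl)-10-hydroxy-6-methyltricyclo[5.3.1.0(1,5)]undec-8-ene-8-carboxylate F10. Mitsunobu esterification of F10 with acid 20 (PPh3, DIAD, toluene, 0 °C to rt) inverts C10 and gives 21.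

**Further compounds**
F1 | step 4 | methyl (6R)-6-[4-(tert-butoxycarbonyl)phenyl]-7,7-dimethoxy-2-methyl-3-(phenylselanyl)heptanoate | COC(=O)C(C)C([Se]c1ccccc1)CC[C@@H](C(OC)OC)c1ccc(C(=O)OC(C)(C)C)cc1
F2 | step 5 | tert-butyl (1R,4S)-1-(dimethoxymethyl)-4-(1-hydroxypropan-2-yl)spiro[4.5]deca-6,9-diene-8-carboxylate | OCC(C)[C@@H]1CC[C@@H](C(OC)OC)C12C=CC(C(=O)OC(C)(C)C)C=C2
F3 | step 5 | tert-butyl (1R,4S)-1-(dimethoxymethyl)-4-(1-oxopropan-2-yl)spiro[4.5]deca-6,9-diene-8-carboxylate | O=CC(C)[C@@H]1CC[C@@H](C(OC)OC)C12C=CC(C(=O)OC(C)(C)C)C=C2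
F4 | step 5 | tert-butyl (1R,2R,5R,6S,7R)-2-(dimethoxymethyl)-6-formyl-6-methyltricyclo[5.3.1.0(1,5)]undec-8-ene-8-carboxylate | C[C@@]1(C=O)[C@H]2C[C@@]3(CC=C2C(=O)OC(C)(C)C)[C@H](C(OC)OC)CC[C@@H]13
F5 | step 5 | tert-butyl (1R,2R,5R,6S,7R)-2-(dimethoxymethyl)-6-(hydroxymethyl)-6-methyltricyclo[5.3.1.0(1,5)]undec-8-ene-8-carboxylate | C[C@@]1(CO)[C@H]2C[C@@]3(CC=C2C(=O)OC(C)(C)C)[C@H](C(OC)OC)CC[C@@H]13
F6 | step 5 | tert-butyl (1R,2R,5R,6S,7R)-6-({[tert-butyl(dimethyl)silyl]oxy}methyl)-2-(dimethoxymethyl)-6-methyltricyclo[5.3.1.0(1,5)]undec-8-ene-8-carboxylate | C[C@@]1(CO[Si](C)(C)C(C)(C)C)[C@H]2C[C@@]3(CC=C2C(=O)OC(C)(C)C)[C@H](C(OC)OC)CC[C@@H]13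
F7 | step 5 | tert-butyl (1S,2R,5S,6S,7R)-6-({[tert-butyl(dimethyl)silyl]oxy}methyl)-2-(dimethoxymethyl)-6-methyl-10-oxotricyclo[5.3.1.0(1,5)]undec-8-ene-8-carboxylate | C[C@@]1(CO[Si](C)(C)C(C)(C)C)[C@H]2C[C@@]3(C(=O)C=C2C(=O)OC(C)(C)C)[C@H](C(OC)OC)CC[C@@H]13
F8 | step 7 | 8-tert-butyl 6-methyl (1S,2R,5R,6S,7S,10R)-2-(dimethoxymethyl)-10-hydroxy-6-methyltricyclo[5.3.1.0(1,5)]undec-8-ene-6,8-dicarboxylate | C[C@@]1(C(=O)OC)[C@H]2C[C@@]3([C@H](O)C=C2C(=O)OC(C)(C)C)[C@H](C(OC)OC)CC[C@@H]13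
F9 | step 7 | tert-butyl (1S,2R,5S,6S,7R,10R)-2-(dimethoxymethyl)-10-hydroxy-6-(hydroxymethyl)-6-methyltricyclo[5.3.1.0(1,5)]undec-8-ene-8-carboxylate | C[C@@]1(CO)[C@H]2C[C@@]3([C@H](O)C=C2C(=O)OC(C)(C)C)[C@H](C(OC)OC)CC[C@@H]13
F10 | step 7 | tert-butyl (1S,2R,5S,6S,7R,10R)-6-({[tert-butyl(dimethyl)silyl]oxy}methyl)-2-(dimethoxymethyl)-10-hydroxy-6-methyltricyclo[5.3.1.0(1,5)]undec-8-ene-8-carboxylate | C[C@@]1(CO[Si](C)(C)C(C)(C)C)[C@H]2C[C@@]3([C@H](O)C=C2C(=O)OC(C)(C)C)[C@H](C(OC)OC)CC[C@@H]13
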